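**Retrosynthetic overview**

1. Numbering (longipinane): C1 ketone, C2=C3 (methyl on C3), C4 and C11 ring-fusion CH, C5 CH, C6 CMe2, C7 CH–O-isovaleryl, C8 CH2, C9 CH–O-tigloyl, C10 C–CH3. Late stage: the C1 enone by allylic oxidation; the O9 and O7 esters from the 7,9-dione 19 by CBS reduction, Evans–Tishchenko reaction and acylation.
2. Key disconnection: the cyclobutane bond C4–C10 and the seven-membered-ring bond C8–C9 are made together from the monocyclic chloro keto nitrile 16 by a dianion cascade (intramolecular nitrile-anion alkylation, then Thorpe–Ziegler-type enolate–nitrile addition).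
3. Enabling feature: the quaternary C10 lies between C4 and C9. With C9 as a nitrile, C10–H is acidic and C10 stands 1,3 to the allylic C4 across the ring C1–C2–C3–C4–C5–C11, so C4–C10 closure gives the cyclobutane C4–C5–C11–C10. The same C9 is then the electrophile for C8, the methyl carbon of the C7 ketone, which closes the ring C4–C5–C6–C7–C8–C9–C10.
4. 16 comes from (R)-carvone: its ten carbons become C1–C5, C11, the C3 methyl, C10, the C10 methyl and C9, and its stereocentre becomes C11. Acetone and ethynyltrimethylsilane deliver C6 (with both methyls), C7 and C8.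
5. Ring order: cyclohexene (from carvone), then cyclobutane and seven-membered ring in step 10; no ring is formed afterwards.

Key step: step 10

Remark: atoms of all intermediates are referred to by the locant they carry in the target. In the carvone-derived monocycles the ring carbonyl carbon is C4, its α′-carbon C5, the side-chain-bearing ring carbon C11, the side-chain CH carbon C10 and its nitrile (or precursor) carbon C9. C10 is carried as a mixture of epimers up to 16; both converge in step 10, where C10 is planar in the anion.

**Route**

Step 1
Reactants: 1 (R)-(−)-carvone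
Product: 2 (5R)-2-methyl-5-(2-methyloxiran-2-yl)cyclohex-2-en-1-one (both epoxide epimers)
Conditions: mCPBA, CH2Cl2, 0 °C
Reagents that add atoms: mCPBA (3-chloroperoxybenzoic acid), OOC(=O)c1cccc(Cl)c1
Why: Prilezhaev epoxidation should take place only at the electron-rich 1,1-disubstituted C10=C9 alkene because the enone alkene is deactivated; C10 forms as both epimers, which is without consequence.

Step 2
Reactants: 2 carvone 8,9-epoxide
Product: 3 2-[(1R)-4-methyl-5-oxocyclohex-3-en-1-yl]propanal (both C10 epimers)
Conditions: BF3·OEt2 (cat.), CH2Cl2, −78 °C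
Reagents that add atoms: none
Why: Meinwald rearrangement: the Lewis acid should open the 2,2-disubstituted epoxide at tertiary C10 and a 1,2-hydride shift from C9 should give the α-branched aldehyde.

Step 3
Reactants: 3 aldehyde
Product: 5 2-[(1R)-4-methyl-5-oxocyclohex-3-en-1-yl]propanenitrile (both C10 epimers), via oxime O-sulfonic acid 4 (not isolated)
Conditions: H2NOSO3H, H2O/MeCN, 23 → 50 °C
Reagents that add atoms: hydroxylamine-O-sulfonic acid, NOS(=O)(=O)O
Why: Condensation at the aldehyde should give the oxime O-sulfonic acid, which loses sulfuric acid on gentle warming (aldehyde-to-nitrile conversion by oxime O-sulfonate elimination); the less electrophilic conjugated ketone should be left alone by one equivalent of reagent.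

Step 4
Reactants: 5 keto nitrile; 6 acetone
Product: 7 2-[(1S)-6-(2-hydroxypropan-2-yl)-4-methyl-5-oxocyclohex-3-en-1-yl]propanenitrile (new group trans to the nitrile side chain)
Conditions: LiN(i-Pr)2, THF, −78 °C; then 6; AcOH quench
Reagents that add atoms: acetone (6), CC(C)=O
Why: Kinetic deprotonation at C5 (the ketone α-CH2 is far more acidic than the tertiary nitrile α-CH) and aldol addition to acetone anti to the C11 side chain should give the tertiary aldol; the C5 configuration is irrelevant because C5 becomes sp2 in step 5.

Step 5
Reactants: 7 aldol adduct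
Product: 9 2-[4-methyl-5-oxo-6-(propan-2-ylidene)cyclohex-3-en-1-yl]propanenitrile (ring CH as in 5), via tertiary mesylate 8 (not isolated)
Conditions: MsCl, Et3N, DMAP (cat.), CH2Cl2, 0 → 23 °C
Reagents that add atoms: none
Why: Sulfene-type mesylation of the tertiary alcohol followed by E1cB elimination through the ketone enolate should give only the conjugated exocyclic isopropylidene ketone (aldol dehydration), under amine conditions too mild to touch the C11–H stereocentre.

Step 6
Reactants: 9 cross-conjugated dienone; 10 ethynyltrimethylsilane
Product: 13 2-[4-methyl-6-(2-methylbut-3-yn-2-yl)-5-oxocyclohex-3-en-1-yl]propanenitrile (the two ring substituents cis), via enol borinate 11 (not isolated), via silylalkyne ketone 12 (not isolated)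
Conditions: 10, n-BuLi, THF, −78 °C; B-methoxy-9-BBN; BF3·OEt2; then 9, pentane, 23 °C; pH 7 buffer; then TBAF, AcOH, THF, 0 °C
Reagents that add atoms: ethynyltrimethylsilane (10), C#C[Si](C)(C)C
Why: Conjugate alkynylation: B-alkynyl-9-BBN reagents transfer the alkynyl group 1,4 through a six-membered boron-chelated transition state that only an s-cis enone can reach, so the exocyclic isopropylidene ketone should react at its fully substituted β-carbon (C6) while the s-trans ring enone is left alone; kinetic protonation of the enol borinate on the face opposite the C11 side chain should set C5 cis to it (contra-thermodynamic) before buffered fluoride removes the silyl group.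

Step 7
Reactants: 13 alkynyl ketone
Product: 14 2-[4-methyl-6-(2-methyl-3-oxobutan-2-yl)-5-oxocyclohex-3-en-1-yl]propanenitrile (the two ring substituents cis)
Conditions: NaAuCl4·2H2O (2 mol %), MeOH/H2O, 65 °C
Reagents that add atoms: water, O
Why: Gold-catalysed Markovnikov hydration of the terminal alkyne should give the C7 methyl ketone under nearly neutral conditions that leave the nitrile and the epimerisable C5–H untouched.

Step 8
Reactants: 14 diketone
Product: 15 2-[5-hydroxy-4-methyl-6-(2-methyl-3-oxobutan-2-yl)cyclohex-3-en-1-yl]propanenitrile (hydroxyl cis to both side chains)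
Conditions: NaBH4, CeCl3·7H2O, MeOH, −78 °C
Reagents that add atoms: none
Why: Luche 1,2-reduction should reduce only the C4 enone carbonyl (the pinacolone-type C7 ketone is much slower at −78 °C), with hydride delivered to the face opposite the two cis substituents at C5 and C11, which gives the all-cis allylic alcohol.

Step 9
Reactants: 15 allylic alcohol
Product: 16 2-[5-chloro-4-methyl-6-(2-methyl-3-oxobutan-2-yl)cyclohex-3-en-1-yl]propanenitrile (side chains cis; chlorine trans to both)
Conditions: PPh3, Cl3CC(O)CCl3, CH2Cl2, 0 °C
Reagents that add atoms: hexachloroacetone, ClC(Cl)(Cl)C(=O)C(Cl)(Cl)Cl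
Why: Appel-type chlorination: chloride should displace the alkoxyphosphonium group at C4 from the unhindered face in an SN2 reaction with inversion and without allylic transposition, which places chlorine trans to both side chains as the backside attack of step 10 requires.

Step 10
Reactants: 16 chloro keto nitrile
Product: 19 longipin-2-ene-7,9-dione (tricyclic β-diketone; ring-fusion centres as in the target), via bicyclic keto nitrile 17 (not isolated), via enaminone 18 (not isolated)
Conditions: LiN(i-Pr)2 (2.3 equiv), THF, −78 → 45 °C; then AcOH/NaOAc buffer (pH 4.5), H2O, 40 °C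
Reagents that add atoms: water, O
Why: Two equivalents of LiN(i-Pr)2 should convert 16 into a dianion (α-lithionitrile at C10, lithium enolate of the C7 methyl ketone); on warming, the nitrile anion, far more nucleophilic than the aggregated enolate and held 1,3-trans to the allylic C4–Cl bond, should displace chloride with inversion in a 4-exo-tet closure of the cyclobutane (intramolecular nitrile-anion alkylation of the Stork cyclobutane type). The nitrile is inert to the enolate while it is metalated and becomes electrophilic only once C10 is quaternary, so the enolate carbon C8 should then add to C9 in a 7-exo-dig Thorpe–Ziegler-type closure of the seven-membered ring, made irreversible by tautomerisation to the lithium enaminone. C4 is set by SN2 inversion of the chloride placed in step 9; C10 is set by the substrate, the slim linear nitrile taking the position that faces the C5 side chain and the methyl the position over the C2=C3 bridge, which is also the only epimer able to reach C8, and both C10 epimers of 16 converge through the planar anion. The step needs nitrile-anion alkylation to outrun five-membered C- or O-alkylation by the ketone enolate and direct substitution to outrun allylic transposition; the reactivity gap between the two anions at low temperature and the trans alignment at C4 are relied on for this. Buffered aqueous work-up should hydrolyse the primary enaminone to the β-diketone without exposing the acid-labile pinene-type alkene to strong acid.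

Step 11
Reactants: 19 β-diketone
Product: 20 (9R)-9-hydroxylongipin-2-en-7-one
Conditions: (S)-2-methyl-CBS-oxazaborolidine (20 mol %), catecholborane, toluene, −40 → −20 °C; aq. NaOH work-up
Reagents that add atoms: none
Why: Corey–Bakshi–Shibata reduction: the C9 carbonyl, flanked by the tied-back cyclobutane carbon, should react faster than the C7 carbonyl next to the gem-dimethyl carbon, and the (S)-catalyst (large group C10, small group C8) should set (9R) irrespective of the weak substrate bias, while catecholborane spares the trisubstituted alkene; reduction at C7 instead would not be lost, since the step could be run with the catalyst enantiomer that sets (7R) there and the two acyl groups could then be introduced in the reverse order.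

Step 12
Reactants: 20 β-hydroxy ketone; 21 tiglaldehyde
Product: 23 (7R,9R)-7-hydroxylongipin-2-en-9-yl (2E)-2-methylbut-2-enoate, via hemiacetal 22 (not isolated)
Conditions: 21 (excess), SmI2 (30 mol %), THF, −10 °C
Reagents that add atoms: tiglaldehyde (21), C/C=C(\C)C=O
Why: Evans–Tishchenko reaction: the samarium-bound hemiacetal formed from the C9 alkoxide and tiglaldehyde should deliver its hydride intramolecularly to the C7 ketone through a six-membered transition state on the face of the C9 oxygen, which sets the 7,9-anti (7R) alcohol and leaves the tigloyl group on O9, so the two oxygens are differentiated without protecting groups.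

Step 13
Reactants: 23 hydroxy tiglate; 24 3-methylbutanoyl chloride
Product: 25 (7R,9R)-7-(3-methylbutanoyloxy)longipin-2-en-9-yl (2E)-2-methylbut-2-enoate
Conditions: 24, pyridine, DMAP (cat.), CH2Cl2, 0 → 23 °C
Reagents that add atoms: 3-methylbutanoyl chloride (24), CC(C)CC(Cl)=O
Why: Acylation of the remaining neopentyl-type secondary alcohol under nucleophilic catalysis by DMAP should give the mixed diester; the trans-1,3 relationship of the two oxygens disfavours acyl migration.

Step 14
Reactants: 25 diester
Product: 26 CNP0194415.1 = (4R,5S,7R,9R,10R,11R)-7-(3-methylbutanoyloxy)-1-oxolongipin-2-en-9-yl (2E)-2-methylbut-2-enoate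
Conditions: CrO3, 3,5-dimethylpyrazole, CH2Cl2, −20 °C
Reagents that add atoms: chromium trioxide, O=[Cr](=O)=O
Why: Allylic oxidation by hexavalent chromium complexed to 3,5-dimethylpyrazole should convert the ring CH2 next to the trisubstituted alkene (C1) into the enone carbonyl, as in the oxidation of α-pinene to verbenone; the bridgehead C4–H cannot give an enone and the enoate alkene of the tiglate is deactivated.

**Compound list**

1 | (R)-(−)-carvone, (5R)-2-methyl-5-(prop-1-en-2-yl)cyclohex-2-en-1-one | CC1=CC[C@@H](C(C)=C)CC1=O | starting material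
2 | (5R)-2-methyl-5-(2-methyloxiran-2-yl)cyclohex-2-en-1-one, both epoxide epimers | CC1=CC[C@@H](C2(C)CO2)CC1=O | intermediate
3 | 2-[(1R)-4-methyl-5-oxocyclohex-3-en-1-yl]propanal, both C10 epimers | CC1=CC[C@@H](C(C)C=O)CC1=O | intermediate
4 | oxime O-sulfonic acid of 3 | CC1=CC[C@@H](C(C)C=NOS(=O)(=O)O)CC1=O | intermediate
5 | 2-[(1R)-4-methyl-5-oxocyclohex-3-en-1-yl]propanenitrile, both C10 epimers | CC1=CC[C@@H](C(C)C#N)CC1=O | intermediate
6 | acetone | CC(C)=O | starting material
7 | 2-[(1S)-6-(2-hydroxypropan-2-yl)-4-methyl-5-oxocyclohex-3-en-1-yl]propanenitrile, ring substituents trans | CC1=CC[C@@H](C(C)C#N)[C@H](C(C)(C)O)C1=O | intermediate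
8 | tertiary methanesulfonate of 7 | CC1=CC[C@@H](C(C)C#N)[C@H](C(C)(C)OS(C)(=O)=O)C1=O | intermediate
9 | 2-[4-methyl-5-oxo-6-(propan-2-ylidene)cyclohex-3-en-1-yl]propanenitrile, ring CH as in 5 | CC1=CC[C@@H](C(C)C#N)C(=C(C)C)C1=O | intermediate
10 | ethynyltrimethylsilane | C#C[Si](C)(C)C | starting material
11 | 9-BBN dienol borinate of 12 | CC1=CC[C@@H](C(C)C#N)C(C(C)(C)C#C[Si](C)(C)C)=C1OB1C2CCCC1CCC2 | intermediate
12 | 2-{4-methyl-6-[2-methyl-4-(trimethylsilyl)but-3-yn-2-yl]-5-oxocyclohex-3-en-1-yl}propanenitrile, ring substituents cis | CC1=CC[C@@H](C(C)C#N)[C@@H](C(C)(C)C#C[Si](C)(C)C)C1=O | intermediate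
13 | 2-[4-methyl-6-(2-methylbut-3-yn-2-yl)-5-oxocyclohex-3-en-1-yl]propanenitrile, ring substituents cis | CC1=CC[C@@H](C(C)C#N)[C@@H](C(C)(C)C#C)C1=O | intermediate
14 | 2-[4-methyl-6-(2-methyl-3-oxobutan-2-yl)-5-oxocyclohex-3-en-1-yl]propanenitrile, ring substituents cis | CC1=CC[C@@H](C(C)C#N)[C@@H](C(C)(C)C(C)=O)C1=O | intermediate
15 | 2-[5-hydroxy-4-methyl-6-(2-methyl-3-oxobutan-2-yl)cyclohex-3-en-1-yl]propanenitrile, hydroxyl cis to both side chains | CC1=CC[C@@H](C(C)C#N)[C@@H](C(C)(C)C(C)=O)[C@H]1O | intermediate
16 | 2-[5-chloro-4-methyl-6-(2-methyl-3-oxobutan-2-yl)cyclohex-3-en-1-yl]propanenitrile, side chains cis, chlorine trans to both | CC1=CC[C@@H](C(C)C#N)[C@@H](C(C)(C)C(C)=O)[C@@H]1Cl | intermediate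
17 | 2,6-dimethyl-7-(2-methyl-3-oxobutan-2-yl)bicyclo[3.1.1]hept-2-ene-6-carbonitrile, nitrile facing the C7 side chain, 6-methyl over the alkene bridge | CC(=O)C(C)(C)[C@@H]1[C@H]2CC=C(C)[C@@H]1[C@@]2(C)C#N | intermediate
18 | 9-aminolongipina-2,8-dien-7-one (enaminone) | NC1=CC(=O)C(C)(C)[C@@H]2[C@H]3CC=C(C)[C@@H]2[C@]31C | intermediate
19 | longipin-2-ene-7,9-dione | O=C1CC(=O)C(C)(C)[C@@H]2[C@H]3CC=C(C)[C@@H]2[C@]31C | intermediate
20 | (9R)-9-hydroxylongipin-2-en-7-one | O[C@@H]1CC(=O)C(C)(C)[C@@H]2[C@H]3CC=C(C)[C@@H]2[C@]31C | intermediate
21 | tiglaldehyde, (2E)-2-methylbut-2-enal | C/C=C(\C)C=O | starting material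
22 | hemiacetal of 20 and 21 (samarium-bound in the flask, drawn as the free hemiacetal) | C/C=C(\C)C(O)O[C@@H]1CC(=O)C(C)(C)[C@@H]2[C@H]3CC=C(C)[C@@H]2[C@]31C | intermediate
23 | (7R,9R)-7-hydroxylongipin-2-en-9-yl (2E)-2-methylbut-2-enoate | C/C=C(\C)C(=O)O[C@@H]1C[C@@H](O)C(C)(C)[C@@H]2[C@H]3CC=C(C)[C@@H]2[C@]31C | intermediate
24 | 3-methylbutanoyl chloride | CC(C)CC(Cl)=O | starting material
25 | (7R,9R)-7-(3-methylbutanoyloxy)longipin-2-en-9-yl (2E)-2-methylbut-2-enoate | C/C=C(\C)C(=O)O[C@@H]1C[C@@H](OC(=O)CC(C)C)C(C)(C)[C@@H]2[C@H]3CC=C(C)[C@@H]2[C@]31C | intermediate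
26 | CNP0194415.1, (4R,5S,7R,9R,10R,11R)-7-(3-methylbutanoyloxy)-1-oxolongipin-2-en-9-yl (2E)-2-methylbut-2-enoate | C/C=C(\C)C(=O)O[C@@H]1C[C@@H](OC(=O)CC(C)C)C(C)(C)[C@@H]2[C@H]3C(=O)C=C(C)[C@@H]2[C@]31C | target

Total step count: 14. Longest linear sequence: 14 steps (1 to 26).

**Steps most likely to fail**

Step 10. What may go wrong: five-membered ring closure by C- or O-alkylation of the ketone enolate at C4, substitution with allylic transposition (attack at C2), loss of HCl to a diene, or an enolate–nitrile addition that stalls at the hindered nitrile. The fallback sets out from 16 and comes back at 19. Me2(t-Bu)SiOTf and Et3N convert the methyl ketone into the tert-butyldimethylsilyl enol ether F1, so that only the nitrile can be metalated. LiN(i-Pr)2 (1.1 equiv) then closes the cyclobutane to the bicyclic silyl enol ether F2. Dilute aqueous HCl in THF releases the methyl ketone 17, which is isolated here. KOt-Bu in t-BuOH/THF effects the Thorpe–Ziegler-type cyclisation to 18, and buffered hydrolysis returns to the route at 19.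

Step 6. What may go wrong: no 1,4-transfer to the fully substituted β-carbon, or protonation and epimerisation that leave the C5 substituent trans to the C11 side chain. The fallback sets out from 5 and comes back at 14. LiN(i-Pr)2 and Me3SiCl give the trimethylsilyl dienol ether F3. Photoredox radical alkylation with 3-bromo-3-methylbutan-2-one (Ru(bpy)3Cl2, visible light) forms the C5–C6 bond and gives the 1,4-diketone directly, expected as the trans isomer F4. Me3SiOTf and Et3N convert F4 into the bis(trimethylsilyl enol ether) F5. Kinetic protodesilylation (TBAF/AcOH, THF, −78 °C), with the proton entering C5 anti to the C11 side chain, should give the cis-diketone and returns to the route at 14.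

Step 12. What may go wrong: slow hemiacetal formation or hydride transfer from the conjugated aldehyde, retro-aldol opening of the seven-membered ring, or acyl migration between O9 and O7. The fallback sets out from 20 and comes back at 23. Yamaguchi esterification with tiglic acid (2,4,6-trichlorobenzoyl chloride, Et3N, DMAP, toluene) gives the β-tigloyloxy ketone F6. A second CBS reduction with the same (S)-catalyst and catecholborane (large group C6, small group C8) sets (7R) under catalyst control and returns to the route at 23.

Further compounds
F1 | step 10 | tert-butyldimethylsilyl enol ether of 16 | CC1=CC[C@@H](C(C)C#N)[C@@H](C(C)(C)C(=C)O[Si](C)(C)C(C)(C)C)[C@@H]1Cl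
F2 | step 10 | tert-butyldimethylsilyl enol ether of 17 | C=C(O[Si](C)(C)C(C)(C)C)C(C)(C)[C@@H]1[C@H]2CC=C(C)[C@@H]1[C@@]2(C)C#N
F3 | step 6 | trimethylsilyl dienol ether of 5 | CC1=CC[C@@H](C(C)C#N)C=C1O[Si](C)(C)C
F4 | step 6 | trans isomer of 14 (C5 epimer) | CC1=CC[C@@H](C(C)C#N)[C@H](C(C)(C)C(C)=O)C1=O
F5 | step 6 | bis(trimethylsilyl enol ether) of F4 | CC1=CC[C@@H](C(C)C#N)C(C(C)(C)C(=C)O[Si](C)(C)C)=C1O[Si](C)(C)C
F6 | step 12 | (9R)-7-oxolongipin-2-en-9-yl (2E)-2-methylbut-2-enoate | C/C=C(\C)C(=O)O[C@@H]1CC(=O)C(C)(C)[C@@H]2[C@H]3CC=C(C)[C@@H]2[C@]31C
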